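## Retrosynthetic overview

1. Endgame: the C1 acetate comes from enolate oxidation trans to the C6 side chain, the side-chain oxirane from a Shi epoxidation, and both tiglates from one diol.
2. Key disconnection C6–C7: a vinyl radical at C7 of the intact (S)-bromodienol side chain is delivered 7-exo to the enone of an epoxyquinol through a temporary O5–SiMe2–O8 tether. This sets C6 cis to O5 and leaves the 1,1-disubstituted alkene in place.
3. Epoxyquinol: o-cresol → toluquinone → catalytic enantioselective Diels–Alder masking with cyclopentadiene → epoxidation → retro-Diels–Alder → reduction anti to the epoxide.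
4. Side chain: 2-bromoacrolein, Brown allylation (sets C8), cross-metathesis to the prenyl group.
5. Ring order: the carbocycle comes from the arene and is never opened; ring oxirane (step 3); temporary dioxasilepane (step 9, removed in the same flask); side-chain oxirane (step 11).

Locants used below: ring C1 (CHOAc), C2 (C=O), C3 (C–Me), C4, C5 (CHO-tigloyl), C6; side chain C7(=C14H2), C8, C9, C10, C11. Tigloyl = (E)-2-methylbut-2-enoyl.

The enantiomer of the oxazaborolidinium catalyst in step 2 is chosen to deliver cyclopentadiene to the quinone face that gives adduct 4 as drawn.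

## Route

Step 1
Reactants: 1 2-methylphenol (o-cresol)
Product: 2 2-methylcyclohexa-2,5-diene-1,4-dione (toluquinone)
Conditions: (KSO3)2NO (2.2 equiv), KH2PO4, H2O/acetone, 0 °C to rt
Reagents that add atoms: potassium nitrosodisulfonate (Fremy's salt), [K+].[K+].[O]N(S(=O)(=O)[O-])S(=O)(=O)[O-]
Why: Teuber oxidation, in which the nitroxyl radical converts a phenol with a free para position into the p-quinone.

Step 2
Reactants: 2 toluquinone; 3 cyclopenta-1,3-diene
Product: 4 (1S,4R,4aS,8aR)-6-methyl-1,4,4a,8a-tetrahydro-1,4-methanonaphthalene-5,8-dione (endo adduct)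
Conditions: 2-(o-tolyl)-3,3-diphenyl-oxazaborolidine·HNTf2 (20 mol %, enantiomer giving adduct 4), CH2Cl2, −95 °C
Reagents that add atoms: none
Why: Catalytic enantioselective Diels–Alder reaction (Corey oxazaborolidinium catalysis) at the unsubstituted quinone C=C with endo selectivity; the four new stereocentres only relay chirality to the epoxide and are erased in step 4.

Step 3
Reactants: 4 endo adduct
Product: 5 (1S,4R,4aS,6S,7R,8aR)-6,7-epoxy-6-methyl-1,4,4a,6,7,8a-hexahydro-1,4-methanonaphthalene-5,8-dione (epoxide anti to the CH=CH bridge)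
Conditions: 30 % H2O2, Na2CO3, acetone/H2O, 0 °C
Reagents that add atoms: hydrogen peroxide, OO
Why: Weitz–Scheffer nucleophilic epoxidation of the remaining ene-dione from the convex face of the cis-fused adduct, which sets C3 and C4 of the target.

Step 4
Reactants: 5 epoxy adduct
Product: 6 (1S,6R)-1-methyl-7-oxabicyclo[4.1.0]hept-3-ene-2,5-dione
Conditions: flash vacuum pyrolysis, 450 °C, 0.05 Torr
Reagents that add atoms: none
Why: Retro-Diels–Alder reaction expels cyclopentadiene and unmasks the C1=C6 enone without touching the epoxide stereocentres.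

Step 5
Reactants: 6 epoxyquinone
Product: 7 (1S,5S,6S)-5-hydroxy-1-methyl-7-oxabicyclo[4.1.0]hept-3-en-2-one
Conditions: NaBH4, CeCl3·7H2O, MeOH, −78 °C
Reagents that add atoms: none
Why: Luche 1,2-reduction with hydride approaching anti to the epoxide oxygen; that face is open at C5 (C4–H) but blocked at C2 by the C3 methyl, so the C5 carbonyl is reduced and the alcohol ends up cis to the epoxide (sets C5).

Step 6
Reactants: 8 allylmagnesium bromide; 9 2-bromoprop-2-enal (2-bromoacrolein)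
Product: 12 (S)-2-bromohexa-1,5-dien-3-ol, via B-allyldiisopinocampheylborane 10 (not isolated), via borinate ester 11 (not isolated)
Conditions: (−)-Ipc2BOMe, Et2O, −78 °C to rt; then 9, −78 °C; NaOH, H2O2, rt
Reagents that add atoms: none
Why: Brown asymmetric allylboration through a chair Zimmerman–Traxler transition state; the reagent from (+)-α-pinene gives the (S)-carbinol (C8), the same facial sense as with benzaldehyde.

Step 7
Reactants: 12 (S)-2-bromohexa-1,5-dien-3-ol; 13 2-methylbut-2-ene (large excess)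
Product: 14 (S)-2-bromo-6-methylhepta-1,5-dien-3-ol
Conditions: second-generation Grubbs catalyst RuCl2(=CHPh)(PCy3)(H2IMes) (5 mol %), CH2Cl2, 40 °C
Reagents that add atoms: none
Why: Olefin cross-metathesis converts the allyl into the prenyl terminus, while the 1,1-disubstituted vinyl bromide is inert to the catalyst.

Step 8
Reactants: 14 (S)-bromodienol; 7 epoxyquinol
Product: 16 (1S,5S,6S)-5-[({[(3S)-2-bromo-6-methylhepta-1,5-dien-3-yl]oxy}dimethylsilyl)oxy]-1-methyl-7-oxabicyclo[4.1.0]hept-3-en-2-one, via chlorosilyl ether 15 (not isolated)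
Conditions: Me2SiCl2 (5 equiv), Et3N, CH2Cl2, −78 to 0 °C; evaporate; then 7, Et3N, DMAP (cat.), CH2Cl2, 0 °C to rt
Reagents that add atoms: dichlorodimethylsilane, C[Si](C)(Cl)Cl
Why: Stepwise silylation (temporary silicon connection) links O8 of the side chain to O5 of the ring as a mixed dimethylsilyl bis-ether.

Step 9
Reactants: 16 silaketal
Product: 18 (1S,4R,5S,6S)-5-hydroxy-4-[(3S)-3-hydroxy-6-methylhepta-1,5-dien-2-yl]-1-methyl-7-oxabicyclo[4.1.0]heptan-2-one, via cyclised silaketal 17 (not isolated)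
Conditions: (Me3Si)3SiH (1.5 equiv), AIBN (0.3 equiv), PhH (0.004 M), 80 °C, syringe pump 8 h; then Bu4NF, AcOH, THF, 0 °C
Reagents that add atoms: none
Why: The silyl radical abstracts bromine and the C7 vinyl radical, held on the O5 face by the tether, adds 7-exo-trig to the enone β-carbon C6 (silicon-tethered intramolecular Giese addition), forming C6–C7 and the C6 stereocentre cis to O5; the C1 α-keto radical is reduced by the silane, (Me3Si)3SiH is used because stannyl radicals open α,β-epoxy ketones, and fluoride then removes the tether.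

Step 10
Reactants: 18 diol; 19 (E)-2-methylbut-2-enoyl chloride (tigloyl chloride, 4 equiv)
Product: 20 (1S,4R,5S,6S)-1-methyl-4-{(3S)-6-methyl-3-[(E)-2-methylbut-2-enoyloxy]hepta-1,5-dien-2-yl}-2-oxo-7-oxabicyclo[4.1.0]heptan-5-yl (E)-2-methylbut-2-enoate
Conditions: pyridine, DMAP (0.2 equiv), CH2Cl2, 0 °C to rt
Reagents that add atoms: none
Why: DMAP-catalysed acylation of both secondary alcohols; the weak base avoids vinylketene formation and the tiglate is the stable (E) isomer.

Step 11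
Reactants: 20 bis-tiglate
Product: 21 (1S,4R,5S,6S)-4-{(3S)-4-[(2R)-3,3-dimethyloxiran-2-yl]-3-[(E)-2-methylbut-2-enoyloxy]but-1-en-2-yl}-1-methyl-2-oxo-7-oxabicyclo[4.1.0]heptan-5-yl (E)-2-methylbut-2-enoate
Conditions: D-fructose-derived Shi ketone (0.3 equiv), KHSO5 (as 2KHSO5·KHSO4·K2SO4), K2CO3, Bu4NHSO4, MeCN/(MeO)2CH2/aq. Na2B4O7 buffer pH 10.5, 0 °C
Reagents that add atoms: potassium peroxymonosulfate, [K+].[O-]S(=O)(=O)OO
Why: Shi asymmetric epoxidation; the chiral dioxirane attacks only the electron-rich trisubstituted C10=C11 alkene (the tiglates and the allylic 1,1-disubstituted alkene are deactivated) through the spiro transition state that gives (10R).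

Step 12
Reactants: 21 epoxy bis-tiglate; 22 acetic anhydride
Product: 24 CNP0407453.3, via alpha-hydroxy ketone 23 (not isolated)
Conditions: KN(SiMe3)2 (1.1 equiv), THF, −78 °C; 2-(phenylsulfonyl)-3-phenyloxaziridine, −78 °C; then 22, DMAP, −78 to 0 °C
Reagents that add atoms: 2-(phenylsulfonyl)-3-phenyloxaziridine (Davis oxaziridine), O=S(=O)(N1OC1c1ccccc1)c1ccccc1
Why: The C2 ketone can enolise only toward C1 (C3 is quaternary), Davis enolate hydroxylation occurs anti to the adjacent C6 side chain to give the trans C1 oxygen (also the equilibrium-favoured diequatorial arrangement), and the alkoxide is acetylated in the same flask.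

## Compound list

1 | 2-methylphenol | Cc1ccccc1O | starting material
2 | 2-methylcyclohexa-2,5-diene-1,4-dione | CC1=CC(=O)C=CC1=O | intermediate
3 | cyclopenta-1,3-diene | C1=CCC=C1 | starting material
4 | (1S,4R,4aS,8aR)-6-methyl-1,4,4a,8a-tetrahydro-1,4-methanonaphthalene-5,8-dione | O=C1C(C)=CC(=O)[C@@H]2[C@@H]3C=C[C@@H](C3)[C@H]12 | intermediate
5 | (1S,4R,4aS,6S,7R,8aR)-6,7-epoxy-6-methyl-1,4,4a,6,7,8a-hexahydro-1,4-methanonaphthalene-5,8-dione | O=C1[C@@]2(C)O[C@H]2C(=O)[C@@H]3[C@@H]4C=C[C@@H](C4)[C@H]13 | intermediate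
6 | (1S,6R)-1-methyl-7-oxabicyclo[4.1.0]hept-3-ene-2,5-dione | O=C1C=CC(=O)[C@@H]2O[C@]12C | intermediate
7 | (1S,5S,6S)-5-hydroxy-1-methyl-7-oxabicyclo[4.1.0]hept-3-en-2-one | O=C1C=C[C@H](O)[C@@H]2O[C@]12C | intermediate
8 | allylmagnesium bromide | C=CC[Mg]Br | starting material
9 | 2-bromoprop-2-enal | C=C(Br)C=O | starting material
10 | (−)-B-allyldiisopinocampheylborane | C=CCB([C@@H]1C[C@@H]2C[C@H]([C@H]1C)C2(C)C)[C@@H]1C[C@@H]2C[C@H]([C@H]1C)C2(C)C | intermediate
11 | (S)-2-bromohexa-1,5-dien-3-yl diisopinocampheylborinate | C=C(Br)[C@@H](OB([C@@H]1C[C@@H]2C[C@H]([C@H]1C)C2(C)C)[C@@H]1C[C@@H]2C[C@H]([C@H]1C)C2(C)C)CC=C | intermediate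
12 | (S)-2-bromohexa-1,5-dien-3-ol | C=C(Br)[C@@H](O)CC=C | intermediate
13 | 2-methylbut-2-ene | CC=C(C)C | starting material
14 | (S)-2-bromo-6-methylhepta-1,5-dien-3-ol | C=C(Br)[C@@H](O)CC=C(C)C | intermediate
15 | {[(3S)-2-bromo-6-methylhepta-1,5-dien-3-yl]oxy}chlorodimethylsilane | C=C(Br)[C@H](CC=C(C)C)O[Si](C)(C)Cl | intermediate
16 | (1S,5S,6S)-5-[({[(3S)-2-bromo-6-methylhepta-1,5-dien-3-yl]oxy}dimethylsilyl)oxy]-1-methyl-7-oxabicyclo[4.1.0]hept-3-en-2-one | C=C(Br)[C@H](CC=C(C)C)O[Si](C)(C)O[C@H]1C=CC(=O)[C@@]2(C)O[C@@H]12 | intermediate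
17 | O5,O8-dimethylsilanediyl derivative of 18 (cis-fused 2,2-dimethyl-1,3-dioxa-2-silepane carrying the exo-methylene at C7) | C=C1[C@@H]2[C@H](O[Si](C)(C)O[C@H]1CC=C(C)C)[C@@H]1O[C@]1(C)C(=O)C2 | intermediate
18 | (1S,4R,5S,6S)-5-hydroxy-4-[(3S)-3-hydroxy-6-methylhepta-1,5-dien-2-yl]-1-methyl-7-oxabicyclo[4.1.0]heptan-2-one | C=C([C@@H]1[C@H](O)[C@@H]2O[C@]2(C)C(=O)C1)[C@H](CC=C(C)C)O | intermediate
19 | (E)-2-methylbut-2-enoyl chloride | ClC(=O)/C(C)=C/C | starting material
20 | (1S,4R,5S,6S)-1-methyl-4-{(3S)-6-methyl-3-[(E)-2-methylbut-2-enoyloxy]hepta-1,5-dien-2-yl}-2-oxo-7-oxabicyclo[4.1.0]heptan-5-yl (E)-2-methylbut-2-enoate | C=C([C@@H]1[C@H](OC(=O)/C(C)=C/C)[C@@H]2O[C@]2(C)C(=O)C1)[C@H](CC=C(C)C)OC(=O)/C(C)=C/C | intermediate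
21 | (1S,4R,5S,6S)-4-{(3S)-4-[(2R)-3,3-dimethyloxiran-2-yl]-3-[(E)-2-methylbut-2-enoyloxy]but-1-en-2-yl}-1-methyl-2-oxo-7-oxabicyclo[4.1.0]heptan-5-yl (E)-2-methylbut-2-enoate | C=C([C@@H]1[C@H](OC(=O)/C(C)=C/C)[C@@H]2O[C@]2(C)C(=O)C1)[C@H](C[C@H]1OC1(C)C)OC(=O)/C(C)=C/C | intermediate
22 | acetic anhydride | CC(=O)OC(C)=O | starting material
23 | (1S,3S,4S,5S,6S)-4-{(3S)-4-[(2R)-3,3-dimethyloxiran-2-yl]-3-[(E)-2-methylbut-2-enoyloxy]but-1-en-2-yl}-3-hydroxy-1-methyl-2-oxo-7-oxabicyclo[4.1.0]heptan-5-yl (E)-2-methylbut-2-enoate | C=C([C@@H]1[C@H](OC(=O)/C(C)=C/C)[C@@H]2O[C@]2(C)C(=O)[C@H]1O)[C@H](C[C@H]1OC1(C)C)OC(=O)/C(C)=C/C | intermediate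
24 | CNP0407453.3: (1S,3S,4R,5S,6S)-3-acetoxy-4-{(3S)-4-[(2R)-3,3-dimethyloxiran-2-yl]-3-[(E)-2-methylbut-2-enoyloxy]but-1-en-2-yl}-1-methyl-2-oxo-7-oxabicyclo[4.1.0]heptan-5-yl (E)-2-methylbut-2-enoate | C=C([C@@H]1[C@H](OC(=O)/C(C)=C/C)[C@@H]2O[C@]2(C)C(=O)[C@H]1OC(C)=O)[C@H](C[C@H]1OC1(C)C)OC(=O)/C(C)=C/C | target

## Step count and risks

Total steps: 12. Longest linear sequence: 10 (steps 1–5 and 8–12, from o-cresol); the side-chain branch is steps 6–7.

Three steps most likely to fail: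

**Step 9 (seven-membered radical closure).** The vinyl radical may be reduced or undergo 1,5-hydrogen transfer from a Si–CH3 before it closes, and cis delivery is less rigidly enforced in a seven-membered ring than in a five- or six-membered one. The fallback sets out from 7 and 14 and comes back at 18; it moves silicon to the alkene terminus so that the closure becomes 6-exo. Compound 14 is dehydrobrominated (LiN(iPr)2, THF, −78 °C) to (S)-6-methylhept-5-en-1-yn-3-ol F1. Compound 7 is silylated with chlorodimethylsilane/Et3N to (1S,5S,6S)-5-[(dimethylsilyl)oxy]-1-methyl-7-oxabicyclo[4.1.0]hept-3-en-2-one F2. In a thiol-catalysed radical chain (tert-dodecanethiol, AIBN, excess F1, PhH, 80 °C) the silyl radical of F2 adds to the alkyne terminus, and the β-silyl vinyl radical closes 6-exo onto C6 to give the cis-fused cyclic alkenylsiloxane F3. Bu4NF in THF/DMF then removes silicon from both C14 and O5 (protodesilylation) to give 18.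

**Step 5 (which carbonyl, which face).** If hydride is delivered syn to the epoxide, or a chelating reagent such as Zn(BH4)2 is needed to secure reduction at C5, the product is the trans alcohol. The fallback sets out from 6 and comes back at 7. The trans-epoxy alcohol (1S,5R,6S)-5-hydroxy-1-methyl-7-oxabicyclo[4.1.0]hept-3-en-2-one F4 is inverted under Mitsunobu conditions (4-nitrobenzoic acid, PPh3, DIAD, THF) to (1S,5S,6S)-1-methyl-2-oxo-7-oxabicyclo[4.1.0]hept-3-en-5-yl 4-nitrobenzoate F5, and K2CO3/MeOH releases 7.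

**Step 12 (late enolate oxidation next to two tiglates).** The C1 enolate could attack the O5 tigloyl carbonyl. The fallback sets out from 17, isolated before the fluoride treatment, and comes back at 24; it moves the enolate chemistry ahead of ester installation. Compound 17 is hydroxylated and acetylated as in step 12 to the 3-acetoxy silaketal F6. Bu4NF/AcOH gives the 3-acetoxy diol F7, tigloyl chloride/pyridine/DMAP gives the bis-tiglate acetate F8, and Shi epoxidation (run near pH 8 to spare the α-acetoxy ketone) gives 24.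

## Further compounds

F1 | step 9 | (S)-6-methylhept-5-en-1-yn-3-ol | C#C[C@@H](O)CC=C(C)C
F2 | step 9 | (1S,5S,6S)-5-[(dimethylsilyl)oxy]-1-methyl-7-oxabicyclo[4.1.0]hept-3-en-2-one | O=C1C=C[C@H](O[SiH](C)C)[C@@H]2O[C@]12C
F3 | step 9 | cis-fused cyclic alkenylsiloxane (O5–SiMe2–C14H=C7 six-membered ring, free C8 alcohol) | C1=C([C@@H]2[C@H](O[Si]1(C)C)[C@@H]3O[C@]3(C)C(=O)C2)[C@H](CC=C(C)C)O
F4 | step 5 | (1S,5R,6S)-5-hydroxy-1-methyl-7-oxabicyclo[4.1.0]hept-3-en-2-one | O=C1C=C[C@@H](O)[C@@H]2O[C@]12C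
F5 | step 5 | (1S,5S,6S)-1-methyl-2-oxo-7-oxabicyclo[4.1.0]hept-3-en-5-yl 4-nitrobenzoate | O=C1C=C[C@H](OC(=O)c3ccc(cc3)[N+](=O)[O-])[C@@H]2O[C@]12C
F6 | step 12 | 3-acetoxy derivative of 17 (acetate trans to the C6 substituent) | C=C1[C@@H]2[C@H](O[Si](C)(C)O[C@H]1CC=C(C)C)[C@@H]1O[C@]1(C)C(=O)[C@H]2OC(C)=O
F7 | step 12 | 3-acetoxy derivative of 18 | C=C([C@@H]1[C@H](O)[C@@H]2O[C@]2(C)C(=O)[C@H]1OC(C)=O)[C@H](CC=C(C)C)O
F8 | step 12 | 3-acetoxy derivative of 20 | C=C([C@@H]1[C@H](OC(=O)/C(C)=C/C)[C@@H]2O[C@]2(C)C(=O)[C@H]1OC(C)=O)[C@H](CC=C(C)C)OC(=O)/C(C)=C/C
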